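**Target's fate.** Target in this flask is reckoned to form from substrate and partner, and to be taken back by leftover substrate.

in all of them: substrate 0.80 M
- theta: partner 0.48 M; run made earlier
- eta: partner 1.9 M; run made earlier
- flask: partner 0.960 M; time 2.0 h

- theta (time / min: target / %, side product / %): 8.00: 38.5, 42.8; 25.0: 23.9, 67.8; 40.0: 22.2, 73.6; 60.0: 20.3, 77.6; 90.0: 19.9, 80.6
- eta (time / min: target / %, side product / %): 20.0: 95.6, 3.9; 40.0: 95.7, 3.6; 60.0: 95.1, 4.3; 80.0: 95.7, 4.2; 90.0: 95.5, 3.8

(scatter of a reading: 0.5 percentage points)

- target at 2.0 h, in percent of the substrate charged
- side product at 2.0 h, in percent of the substrate charged
- amount of target if the flask were left three thousand times as long, in percent of the substrate charged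

- percentages count the substrate that a species holds: one side product counts as two

**The count.** In theta at 90.0 min, target plus half the side product comes to 60.2%, and the partner charge is 60.0% of the substrate. This reads as one partner making one target, and one side product taking up one target and one further substrate.

**The rule.** Dividing the rate of side-product formation by the rate of partner use removes time and substrate: dc_side/dc_partner = −r·c_target/c_partner, where r is the rate constant of side-product formation over that of partner use. Taking c_target as the partner used, this integrates to c_side = r[c_charged·ln(c_charged/c_end) − (c_charged − c_end)], where c_charged and c_end are the partner at the start and at the end. With substrate gone, the partner used equals substrate charged minus c_side.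

**Two ways.** At 90.0 min eta holds 99.3% as target plus side product, so its substrate is taken as gone. Its side-product column averages 3.96%, which gives r = 0.0697. Its target column falls short of complete conversion by 4.48%, which gives 0.0794. These are different readings, and their gap of 0.52 percentage points stands beside a scatter of 0.5 points per reading. Their mean, 0.0746, is carried as r, the ratio of those two rate constants, the selectivity factor.

**This flask.** Partner exceeds substrate, so substrate is reckoned to run out first. A trial c_side of 0.0500 M returns 0.0529 M, and that returns 0.0521 M. This reckoning therefore gives side product 13.0% and target 87.0%. Eta stands flat from 20.0 min to 90.0 min, so the target in this flask at 2.0 h and the long-time target are reckoned the same, though 2.0 h is later than any reading.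

**The forecast.** It gives target 88%, side product 12% and 88% in the long run, holding that “nothing is left to react”. Its side product lies 1 point below the reckoning here.

**The result.** The flask gives target 86.5%, side product 13.5%, and 86.5% in the long run.

    substrate + partner → target + by-product (k = 0.0539 /M/s)
    substrate + target → side product (k = 0.00423 /M/s)
    partner ⇌ dormant form (K = 1.20, k = 3.24 × 10⁻⁴ /s)

**The neighbour.** The reckoned 13.0% stands beside the flask's 13.5%. A neighbour flask changes one setting, the substrate, to 0.20 M, which makes 4.80 equiv of partner. The same r, with c_side neglected in the partner used, gives c_side = 0.00181 M, so side product is 1.81%. That neighbour flask gives 1.88% side product and 98.1% target.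

The numbers in the tables were computed with made-up constants; noise was put on by code.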